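**Retrosynthetic overview**

1. The last step removes a vinyl triflate (the masked ring-A diene) and an N-allyloxycarbonyl group from 24; the quinone of 24 comes from oxidation of a 1-naphthol.
2. Key disconnection: rings D (quinone) and E (thiazine dioxide) are closed together by a thermal intramolecular dehydrogenative Diels–Alder reaction. It joins the ring-C carbon para to the quaternary centre to the alkyne carbon that becomes the quinone C=O next to sulfur, and the N-bearing carbon to the S-bearing carbon of the quinone C=C.
3. Enabling feature: the N–CH2–CH2–SO2 chain of ring E is a ready four-atom tether between the enol carbon of the aryl ketone and a sulfonyl alkyne; the ring-C C=C next to that ketone completes the diene, and the quaternary carbon blocks the other ortho CH.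
4. Rings A and B and the stereocentre: racemic benzoxepinedione 7 (ring B built on ring C) undergoes a stereoconvergent phase-transfer Robinson annulation with ethyl vinyl ketone; Tf2O then gives the dienol lactone as its dienyl triflate.
5. Ring order: C (bought) → B → A → D and E (one step) → quinone.

Key step: step 15

Assumption: 1 is taken as a catalogue compound; it is also the product of hydrolysing the less hindered ester of dimethyl 2-bromoterephthalate.

**Route**

Step 1
Reactants: 1 3-bromo-4-(methoxycarbonyl)benzoic acid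
Product: 2 4-tert-butyl 1-methyl 2-bromobenzene-1,4-dicarboxylate
Conditions: Boc2O, DMAP (cat.), t-BuOH, THF, 40 °C
Reagents that add atoms: di-tert-butyl dicarbonate CC(C)(C)OC(=O)OC(=O)OC(C)(C)C
Why: DMAP-catalysed tert-butyl esterification through the mixed carbonic anhydride should differentiate the two carboxyls, so that the para one can be freed with acid late in the route.

Step 2
Reactants: 2 4-tert-butyl 1-methyl 2-bromobenzene-1,4-dicarboxylate; 3 4,4,5,5-tetramethyl-2-vinyl-1,3,2-dioxaborolane
Product: 4 4-tert-butyl 1-methyl 2-vinylbenzene-1,4-dicarboxylate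
Conditions: PdCl2(dppf) (3 mol%), K2CO3, dioxane/H2O, 80 °C
Reagents that add atoms: none
Why: Suzuki–Miyaura coupling of an electron-poor aryl bromide with a vinylboronate is routine and should leave both esters untouched.

Step 3
Reactants: 4 4-tert-butyl 1-methyl 2-vinylbenzene-1,4-dicarboxylate
Product: 5 4-tert-butyl 1-methyl 2-(1-oxopropan-2-yl)benzene-1,4-dicarboxylate (racemic)
Conditions: Rh(acac)(CO)2 (0.5 mol%), PPh3, CO/H2 (1:1, 40 bar), toluene, 40 °C
Reagents that add atoms: carbon monoxide [C-]#[O+]
Why: Rhodium-catalysed hydroformylation of styrenes is branched-selective (benzylic rhodium alkyl) and should give the 2-arylpropanal; its stereocentre is labile and of no consequence.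

Step 4
Reactants: 5 4-tert-butyl 1-methyl 2-(1-oxopropan-2-yl)benzene-1,4-dicarboxylate
Product: 6 4-tert-butyl 1-methyl 2-(4-hydroxy-3-oxobutan-2-yl)benzene-1,4-dicarboxylate (racemic)
Conditions: paraformaldehyde, 3-benzyl-5-(2-hydroxyethyl)-4-methylthiazolium chloride (10 mol%), i-Pr2NEt (10 mol%), THF, 60 °C
Reagents that add atoms: formaldehyde (from paraformaldehyde) C=O
Why: Thiazolium-carbene-catalysed cross-acyloin reaction (hydroxymethylation) should add the acyl-anion equivalent of the aldehyde to formaldehyde, which outruns self-condensation of the hindered α-branched aldehyde.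

Step 5
Reactants: 6 4-tert-butyl 1-methyl 2-(4-hydroxy-3-oxobutan-2-yl)benzene-1,4-dicarboxylate
Product: 7 tert-butyl 5-methyl-1,4-dioxo-1,3,4,5-tetrahydro-2-benzoxepine-7-carboxylate (racemic)
Conditions: Bu2SnO (10 mol%), toluene, 110 °C, 4 Å molecular sieves
Reagents that add atoms: none
Why: Tin-catalysed intramolecular transesterification (lactonisation) should close the seven-membered ring B on the ortho methyl ester only, since the para tert-butyl ester is out of reach; the benzylic stereocentre stays racemic and labile.

Step 6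
Reactants: 7 tert-butyl 5-methyl-1,4-dioxo-1,3,4,5-tetrahydro-2-benzoxepine-7-carboxylate; 8 pent-1-en-3-one
Product: 10 tert-butyl (11bS)-4,11b-dimethyl-3,7-dioxo-1,2,3,5,7,11b-hexahydrodibenzo[c,e]oxepine-10-carboxylate, via Michael adduct 9 (not isolated)
Conditions: N-(9-anthracenylmethyl)cinchonidinium or -cinchoninium chloride (10 mol%, whichever has the handedness required for 10), Cs2CO3 (0.2 equiv), toluene, −20 °C; then pyrrolidine (0.3 equiv), AcOH (0.3 equiv), 50 °C
Reagents that add atoms: none
Why: Robinson annulation as an asymmetric phase-transfer Michael addition followed by amine-catalysed aldol condensation: the acidic benzylic C–H of racemic 7 gives a planar enolate, the cinchona ammonium ion pair shields one face so that both enantiomers of 7 should converge on the (S) quaternary centre (one calibration run settles which of the pseudoenantiomeric salts is used), and the enamine of the ethyl ketone closes ring A on the ring ketone.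

Step 7
Reactants: 10 tert-butyl (11bS)-4,11b-dimethyl-3,7-dioxo-1,2,3,5,7,11b-hexahydrodibenzo[c,e]oxepine-10-carboxylate
Product: 11 tert-butyl (11bS)-4,11b-dimethyl-7-oxo-3-(trifluoromethylsulfonyloxy)-1,2,7,11b-tetrahydrodibenzo[c,e]oxepine-10-carboxylate
Conditions: Tf2O, 2,6-di-tert-butyl-4-methylpyridine, CH2Cl2, 0 °C → rt
Reagents that add atoms: triflic anhydride O=S(=O)(OS(=O)(=O)C(F)(F)F)C(F)(F)F
Why: Thermodynamic enol triflation of an enone with Tf2O and a hindered pyridine (as with steroidal 4-en-3-ones) should remove the γ-hydrogen on the O–CH2 carbon and give the linearly conjugated dienyl triflate, which is already the dienol lactone of the target with its electron-rich diene masked.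

Step 8
Reactants: 11 tert-butyl (11bS)-4,11b-dimethyl-7-oxo-3-(trifluoromethylsulfonyloxy)-1,2,7,11b-tetrahydrodibenzo[c,e]oxepine-10-carboxylate
Product: 12 (11bS)-4,11b-dimethyl-7-oxo-3-(trifluoromethylsulfonyloxy)-1,2,7,11b-tetrahydrodibenzo[c,e]oxepine-10-carboxylic acid
Conditions: TFA/CH2Cl2 (1:4), 0 °C → rt
Reagents that add atoms: none
Why: Acidolysis of the tert-butyl ester (loss of isobutene) should free the para carboxyl, enol triflate and enol lactone being stable to TFA.

Step 9
Reactants: 12 (11bS)-4,11b-dimethyl-7-oxo-3-(trifluoromethylsulfonyloxy)-1,2,7,11b-tetrahydrodibenzo[c,e]oxepine-10-carboxylic acid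
Product: 14 (11bS)-10-(2-diazoacetyl)-4,11b-dimethyl-7-oxo-1,2,7,11b-tetrahydrodibenzo[c,e]oxepin-3-yl trifluoromethanesulfonate, via acid chloride 13 (not isolated)
Conditions: (COCl)2, DMF (cat.), CH2Cl2, 0 °C; then TMSCHN2, MeCN/THF, 0 °C
Reagents that add atoms: (trimethylsilyl)diazomethane C[Si](C)(C)C=[N+]=[N-]
Why: Acid chloride formation and acylation of the diazoalkane (first stage of an Arndt–Eistert sequence) should give the α-diazoketone without touching enol lactone or triflate.

Step 10
Reactants: 15 2-aminoethanethiol hydrochloride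
Product: 16 allyl (2-sulfanylethyl)carbamate
Conditions: diallyl dicarbonate, Et3N, MeOH (degassed), 0 °C
Reagents that add atoms: diallyl dicarbonate C=CCOC(=O)OC(=O)OCC=C
Why: Chemoselective N-acylation of the amine by the dicarbonate should install a carbamate that survives heat and is later removed by palladium.

Step 11
Reactants: 16 allyl (2-sulfanylethyl)carbamate
Product: 17 allyl (2-{[(trimethylsilyl)ethynyl]sulfanyl}ethyl)carbamate
Conditions: 1-[(trimethylsilyl)ethynyl]-1,2-benziodoxol-3(1H)-one, 1,1,3,3-tetramethylguanidine, THF, rt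
Reagents that add atoms: 1-[(trimethylsilyl)ethynyl]-1,2-benziodoxol-3(1H)-one C[Si](C)(C)C#CI1OC(=O)c2ccccc12
Why: Electrophilic alkynylation of a thiolate with an ethynylbenziodoxolone reagent is fast and selective for sulfur.

Step 12
Reactants: 17 allyl (2-{[(trimethylsilyl)ethynyl]sulfanyl}ethyl)carbamate
Product: 18 allyl (2-{[(trimethylsilyl)ethynyl]sulfonyl}ethyl)carbamate
Conditions: mCPBA (2.2 equiv), CH2Cl2, 0 °C → rt
Reagents that add atoms: 3-chloroperoxybenzoic acid OOC(=O)c1cccc(Cl)c1
Why: Peracid oxidation of the alkynyl sulfide to the sulfone should be faster than epoxidation of the allyl ester alkene, and it turns the alkyne into a strong dienophile whose silyl cap tempers its sensitivity to base.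

Step 13
Reactants: 14 (11bS)-10-(2-diazoacetyl)-4,11b-dimethyl-7-oxo-1,2,7,11b-tetrahydrodibenzo[c,e]oxepin-3-yl trifluoromethanesulfonate; 18 allyl (2-{[(trimethylsilyl)ethynyl]sulfonyl}ethyl)carbamate
Product: 19 allyl N-{2-oxo-2-[(11bS)-4,11b-dimethyl-7-oxo-3-(trifluoromethylsulfonyloxy)-1,2,7,11b-tetrahydrodibenzo[c,e]oxepin-10-yl]ethyl}-N-(2-{[(trimethylsilyl)ethynyl]sulfonyl}ethyl)carbamate
Conditions: Rh2(OAc)4 (2 mol%), CH2Cl2, 40 °C, slow addition of 14
Reagents that add atoms: none
Why: Dirhodium-carbenoid N–H insertion of an α-diazoketone into a carbamate should form the C–N bond under neutral conditions, so the carbamate N–H and the alkynyl sulfone never meet a base.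

Step 14
Reactants: 19 the α-amido ketone of step 13
Product: 20 (Z)-tert-butyldimethylsilyl enol ether of 19 (Ar–C(OSiMe2t-Bu)=CH–N; oxygen cis to nitrogen)
Conditions: TBSOTf, Et3N, CH2Cl2, 0 °C
Reagents that add atoms: tert-butyldimethylsilyl triflate CC(C)(C)[Si](C)(C)OS(=O)(=O)C(F)(F)F
Why: Soft enolisation of the aryl ketone with silyl triflate and amine should give the Z enol ether, the isomer that avoids allylic strain between the aryl ring and the amido substituent.

Step 15
Reactants: 20 (Z)-tert-butyldimethylsilyl enol ether of 19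
Product: 22 O-silyl C-silyl N-Alloc naphtho-fused thiazine dioxide (ring D aromatic; round ring D from the former ketone carbon: OSiMe2t-Bu then N(Alloc) then SO2 then SiMe3; N–CH2CH2–SO2 closes ring E; rings A and B as in 11), via cycloadduct 21 (not isolated)
Conditions: PhNO2 (0.02 M), 165 °C, sealed tube, N2
Reagents that add atoms: none
Why: Proposed new method: on heating, the 2-amido-1-siloxystyrene unit of 20 (the ring-C C=C next to the enol ether plus the enol ether C=C) should act as an electron-rich diene toward the tethered sulfonyl-activated silylalkyne in a concerted intramolecular [4+2] cycloaddition, and the isoaromatic cis-1,4-dihydro adduct 21 should expel H2 to give the naphthalene; the closest known reaction type is the thermal dehydrogenative (didehydro) Diels–Alder reaction of styrene-ynes to naphthalenes. Ring D closes as the six-membered cycloadduct ring, and ring E closes in the same event as the six-membered ring spanned by the four-atom N–CH2–CH2–SO2 tether attached to the diene terminus, so the aryl–C(alkyne) bond and the C(enol)–C(sulfonyl) bond form together. No lasting stereocentre is made: the two sp3 CH centres of 21 are cis by suprafacial addition and vanish on aromatisation, and the quaternary centre is remote and untouched. The positions of sulfur and nitrogen are fixed by the tether, and of the two ortho carbons of ring C only the one para to the quaternary carbon can react, because the other is flanked by that quaternary carbon. The Z enol ether keeps the tether on the outside of the diene, the donors (OSi, N) and the acceptor (SO2) are matched for bonding of the arene carbon to the β-alkyne carbon, and loss of H2 instead of silanol keeps the oxygen needed for the quinone.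

Step 16
Reactants: 22 O-silyl C-silyl N-Alloc naphtho-fused thiazine dioxide
Product: 24 N-allyloxycarbonyl 3-(trifluoromethylsulfonyloxy) derivative of the target (quinone present; ring A still the dienyl triflate), via naphthol 23 (not isolated)
Conditions: TBAF, AcOH, THF, 0 °C → rt; then PhI(OCOCF3)2, MeCN/H2O (4:1), 0 °C
Reagents that add atoms: water O
Why: Fluoride should cleave the silyl ether and protodesilylate the aryl silane flanked by the sulfonyl group, and hypervalent-iodine oxidation of a 1-naphthol with a free para position gives the 1,4-quinone (any surviving aryl–Si would be replaced at the same carbon); the triflate keeps the diene inert to the oxidant.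

Step 17
Reactants: 24 N-allyloxycarbonyl 3-(trifluoromethylsulfonyloxy) derivative of the target
Product: 25 CNP0348176.1 (target, S configuration)
Conditions: Pd(OAc)2 (10 mol%), PPh3 (20 mol%), HCO2H, Bu3N, DMF, 60 °C; then air
Reagents that add atoms: none
Why: Palladium-catalysed formate reduction of the enol triflate and π-allyl cleavage of the allyl carbamate (formate as hydride source and allyl scavenger) should unveil the diene and the N–H in one operation, any hydroquinone being re-oxidised by air.

**Compound list**

1 | 3-bromo-4-(methoxycarbonyl)benzoic acid | COC(=O)c1ccc(cc1Br)C(=O)O | starting material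
2 | 4-tert-butyl 1-methyl 2-bromobenzene-1,4-dicarboxylate | COC(=O)c1ccc(cc1Br)C(=O)OC(C)(C)C | intermediate
3 | 4,4,5,5-tetramethyl-2-vinyl-1,3,2-dioxaborolane | C=CB1OC(C)(C)C(C)(C)O1 | starting material
4 | 4-tert-butyl 1-methyl 2-vinylbenzene-1,4-dicarboxylate | COC(=O)c1ccc(cc1C=C)C(=O)OC(C)(C)C | intermediate
5 | 4-tert-butyl 1-methyl 2-(1-oxopropan-2-yl)benzene-1,4-dicarboxylate (racemic) | COC(=O)c1ccc(cc1C(C)C=O)C(=O)OC(C)(C)C | intermediate
6 | 4-tert-butyl 1-methyl 2-(4-hydroxy-3-oxobutan-2-yl)benzene-1,4-dicarboxylate (racemic) | COC(=O)c1ccc(cc1C(C)C(=O)CO)C(=O)OC(C)(C)C | intermediate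
7 | tert-butyl 5-methyl-1,4-dioxo-1,3,4,5-tetrahydro-2-benzoxepine-7-carboxylate (racemic, stereocentre labile) | CC1C(=O)COC(=O)c2ccc(cc12)C(=O)OC(C)(C)C | intermediate
8 | pent-1-en-3-one | CCC(=O)C=C | starting material
9 | tert-butyl (5S)-5-methyl-1,4-dioxo-5-(3-oxopentyl)-1,3,4,5-tetrahydro-2-benzoxepine-7-carboxylate | CCC(=O)CC[C@]1(C)C(=O)COC(=O)c2ccc(cc21)C(=O)OC(C)(C)C | intermediate
10 | tert-butyl (11bS)-4,11b-dimethyl-3,7-dioxo-1,2,3,5,7,11b-hexahydrodibenzo[c,e]oxepine-10-carboxylate | O=C1CC[C@]2(C)C(=C1C)COC(=O)c1ccc(cc12)C(=O)OC(C)(C)C | intermediate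
11 | tert-butyl (11bS)-4,11b-dimethyl-7-oxo-3-(trifluoromethylsulfonyloxy)-1,2,7,11b-tetrahydrodibenzo[c,e]oxepine-10-carboxylate | CC1=C(OS(=O)(=O)C(F)(F)F)CC[C@]2(C)C1=COC(=O)c1ccc(cc12)C(=O)OC(C)(C)C | intermediate
12 | (11bS)-4,11b-dimethyl-7-oxo-3-(trifluoromethylsulfonyloxy)-1,2,7,11b-tetrahydrodibenzo[c,e]oxepine-10-carboxylic acid | CC1=C(OS(=O)(=O)C(F)(F)F)CC[C@]2(C)C1=COC(=O)c1ccc(cc12)C(=O)O | intermediate
13 | acid chloride of 12 | CC1=C(OS(=O)(=O)C(F)(F)F)CC[C@]2(C)C1=COC(=O)c1ccc(cc12)C(=O)Cl | intermediate
14 | (11bS)-10-(2-diazoacetyl)-4,11b-dimethyl-7-oxo-1,2,7,11b-tetrahydrodibenzo[c,e]oxepin-3-yl trifluoromethanesulfonate | CC1=C(OS(=O)(=O)C(F)(F)F)CC[C@]2(C)C1=COC(=O)c1ccc(cc12)C(=O)C=[N+]=[N-] | intermediate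
15 | 2-aminoethanethiol hydrochloride | [NH3+]CCS.[Cl-] | starting material
16 | allyl (2-sulfanylethyl)carbamate | C=CCOC(=O)NCCS | intermediate
17 | allyl (2-{[(trimethylsilyl)ethynyl]sulfanyl}ethyl)carbamate | C=CCOC(=O)NCCSC#C[Si](C)(C)C | intermediate
18 | allyl (2-{[(trimethylsilyl)ethynyl]sulfonyl}ethyl)carbamate | C=CCOC(=O)NCCS(=O)(=O)C#C[Si](C)(C)C | intermediate
19 | allyl N-{2-oxo-2-[10-yl of the core of 11]ethyl}-N-(2-{[(trimethylsilyl)ethynyl]sulfonyl}ethyl)carbamate | CC1=C(OS(=O)(=O)C(F)(F)F)CC[C@]2(C)C1=COC(=O)c1ccc(cc12)C(=O)CN(CCS(=O)(=O)C#C[Si](C)(C)C)C(=O)OCC=C | intermediate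
20 | (Z)-tert-butyldimethylsilyl enol ether of 19 (O cis to N) | CC1=C(OS(=O)(=O)C(F)(F)F)CC[C@]2(C)C1=COC(=O)c1ccc(cc12)/C(O[Si](C)(C)C(C)(C)C)=C/N(CCS(=O)(=O)C#C[Si](C)(C)C)C(=O)OCC=C | intermediate
21 | [4+2] cycloadduct (ring C dearomatised; the two new CH centres cis, either face relative to the quaternary centre) | CC1=C(OS(=O)(=O)C(F)(F)F)CC[C@]2(C)C1=COC(=O)C1=CC3C(C=C12)=C(O[Si](C)(C)C(C)(C)C)C1N(C(=O)OCC=C)CCS(=O)(=O)C1=C3[Si](C)(C)C | intermediate
22 | O-silyl C-silyl N-Alloc naphtho-fused thiazine dioxide | CC1=C(OS(=O)(=O)C(F)(F)F)CC[C@]2(C)C1=COC(=O)c1cc3c(cc12)c(O[Si](C)(C)C(C)(C)C)c1N(C(=O)OCC=C)CCS(=O)(=O)c1c3[Si](C)(C)C | intermediate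
23 | desilylated 1-naphthol (free para CH) | CC1=C(OS(=O)(=O)C(F)(F)F)CC[C@]2(C)C1=COC(=O)c1cc3c(cc12)c(O)c1N(C(=O)OCC=C)CCS(=O)(=O)c1c3 | intermediate
24 | N-allyloxycarbonyl 3-(trifluoromethylsulfonyloxy) derivative of the target | CC1=C(OS(=O)(=O)C(F)(F)F)CC[C@]2(C)C1=COC(=O)c1cc3c(cc12)C(=O)C1=C(C3=O)S(=O)(=O)CCN1C(=O)OCC=C | intermediate
25 | CNP0348176.1, (S)-dienol lactone thiazino-naphthoquinone | CC1=CCC[C@]2(C)C1=COC(=O)c1cc3c(cc12)C(=O)C1=C(C3=O)S(=O)(=O)CCN1 | target

**Step count and risks**

Total step count: 17. Longest linear sequence: 14 (steps 1–9 and 13–17); steps 10–12 make side chain 18.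

Step 15 (Proposed new method). What may go wrong: a stepwise ionic addition of the enol ether carbon to the β-alkyne carbon (giving a seven-membered ring), a hydrogen shift followed by loss of silanol instead of H2, or decomposition before cycloaddition. The fallback sets out from 12 and comes back at 24, using known chemistry. Acid chloride 13 (as in step 9) with dimethylsulfoxonium methylide (Me3S(O)I, KOt-Bu, THF, 0 °C) gives the β-keto sulfoxonium ylide F1. Trivalent-rhodium-catalysed C–H activation and [4+2] annulation of F1 with alkyne 18 ([Cp*RhCl2]2, AgSbF6, Zn(OTf)2, DCE, 80 °C; loss of DMSO) gives the naphthol F2; the aryl group should add to the silyl-bearing β-carbon of the acetylenic sulfone (conjugate sense), which would have to be confirmed. PhI(OCOCF3)2 in aqueous MeCN oxidises F2 with replacement of silicon to the sulfonylquinone F3. K2CO3 in DMF under air closes ring E by conjugate addition of the carbamate nitrogen and re-oxidation, which gives 24.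

Step 6. What may go wrong: poor facial selectivity in the ion pair (low enantiomeric purity), slow Michael addition, or base-induced opening of the keto lactone. The fallback sets out from 7 and comes back at 10: the annulation is run without chiral catalyst (DBU cat., then pyrrolidine/AcOH) to the racemic enone F4, which is resolved by preparative chromatography on a chiral stationary phase; the (S) enantiomer is 10.

Step 13. What may go wrong: diversion of the carbenoid to cyclopropanation of the allyl group, to dimerisation, or to attack by the carbamate carbonyl oxygen. The fallback sets out from 14 and comes back at 19: 48% HBr converts 14 into the α-bromoketone F5; the sodium salt of sulfide-level carbamate 17 (NaH, DMF, 0 °C), which carries no electrophilic alkyne, is N-alkylated by F5 to the alkynyl sulfide F6; mCPBA then oxidises sulfur to the sulfone, which gives 19.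

**Further compounds**

F1 | step 15 | β-keto sulfoxonium ylide from 13 | CC1=C(OS(=O)(=O)C(F)(F)F)CC[C@]2(C)C1=COC(=O)c1ccc(cc12)C(=O)C=S(C)(C)=O
F2 | step 15 | 1-naphthol with the sulfonylethyl carbamate chain and SiMe3 on ring D | CC1=C(OS(=O)(=O)C(F)(F)F)CC[C@]2(C)C1=COC(=O)c1cc3c(cc12)c(O)cc(S(=O)(=O)CCNC(=O)OCC=C)c3[Si](C)(C)C
F3 | step 15 | 2-sulfonyl-1,4-naphthoquinone with open carbamate chain | CC1=C(OS(=O)(=O)C(F)(F)F)CC[C@]2(C)C1=COC(=O)c1cc3c(cc12)C(=O)C=C(S(=O)(=O)CCNC(=O)OCC=C)C3=O
F4 | step 6 | racemic 10 | O=C1CCC2(C)C(=C1C)COC(=O)c1ccc(cc12)C(=O)OC(C)(C)C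
F5 | step 13 | α-bromoketone from 14 | CC1=C(OS(=O)(=O)C(F)(F)F)CC[C@]2(C)C1=COC(=O)c1ccc(cc12)C(=O)CBr
F6 | step 13 | alkynyl sulfide analogue of 19 | CC1=C(OS(=O)(=O)C(F)(F)F)CC[C@]2(C)C1=COC(=O)c1ccc(cc12)C(=O)CN(CCSC#C[Si](C)(C)C)C(=O)OCC=C
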